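**Retrosynthetic overview**
1. The enal comes from α-methylenation of a C2-acetaldehyde side chain, itself from a Weinreb amide; the tiglate comes from the (R)-carbinol, made by asymmetric transfer hydrogenation of the 5-acetyl group.
2. The cis-3-acetoxy-2-(carbamoylmethyl) unit comes from ring-opening and acetylation of a cis-fused γ-lactone, whose ring fusion guarantees the 2,3-cis relationship.
3. Key disconnection: the C2–C3 bond, made from a carbene-generated homoenolate (C2, the β-carbon of a β-aryloxy enal) and the aryl aldehyde carbon (C3). Both carbons are electrophilic in the substrate, and both stereocentres are set together.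
4. The β-aryloxy enal comes from 5-acetylsalicylaldehyde and propynal by oxa-Michael addition.
5. Ring order: the benzene ring (ring A) is bought; the dihydrofuran ring (ring B) and a temporary lactone (ring C) close in the same step; ring C is opened in the next step.

Assumption: 5-acetyl-2-hydroxybenzaldehyde and propynal are bought as catalogue compounds, and the (5aR,10bS) antipode of the triazolium salt is taken to give the (3aS,8bS) lactone; if the first run gives the mirror-image lactone, the other commercial antipode is used with nothing else changed.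

**Route**

Step 1
Reactants: 1 5-acetyl-2-hydroxybenzaldehyde; 2 propynal
Product: 3 (2E)-3-(4-acetyl-2-formylphenoxy)prop-2-enal
Conditions: N-methylmorpholine (10 mol%), CH2Cl2, −20 → 0 °C, 2 added slowly
Reagents that add atoms: none
Why: Amine-catalysed oxa-Michael (conjugate) addition of the acidic phenol to the ynal, the reaction type used to make aryloxyacrylates from salicylaldehydes and propiolates; reversible addition gives the (E)-enal and no stereocentre is formed.

Step 2
Reactants: 3 (2E)-3-(4-acetyl-2-formylphenoxy)prop-2-enal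
Product: 4 (3aS,8bS)-7-acetyl-3a,8b-dihydrofuro[3,2-b][1]benzofuran-2(3H)-one (cis-fused γ-lactone on the dihydrobenzofuran)
Conditions: (5aR,10bS)-2-(2,4,6-trimethylphenyl)-5a,10b-dihydro-4H,6H-indeno[2,1-b][1,2,4]triazolo[4,3-d][1,4]oxazin-2-ium chloride (10 mol%), 1,8-diazabicyclo[5.4.0]undec-7-ene (8 mol%), toluene (0.05 M), 4 Å molecular sieves, 0 → 25 °C
Reagents that add atoms: none
Why: Proposed new method: the N-mesityl triazolylidene should add to the unhindered enal formyl group rather than to the ortho-disubstituted aryl aldehyde, turning the enal into a catalyst-bound homoenolate whose β-carbon (the aryloxy-bearing carbon, an electrophile in the free enal) attacks the neighbouring aryl aldehyde 5-exo-trig, after which the new alkoxide is acylated by the acyl azolium, which is geometrically possible only for the cis-fused 5/5 lactone, so the C2–C3 cis relationship is enforced by the ring fusion and the aminoindanol backbone selects the face; the closest known reaction type is the carbene-catalysed homoenolate annulation of enals with aldehydes to cis-γ-butyrolactones.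

Step 3
Reactants: 4 (3aS,8bS)-7-acetyl-3a,8b-dihydrofuro[3,2-b][1]benzofuran-2(3H)-one
Product: 6 (2S,3S)-5-acetyl-2-{2-[methoxy(methyl)amino]-2-oxoethyl}-2,3-dihydro-1-benzofuran-3-yl acetate, via hydroxy Weinreb amide 5 (not isolated)
Conditions: MeNH(OMe)·HCl (3 equiv), AlMe3 (3 equiv), CH2Cl2, 0 °C; aq. potassium sodium tartrate work-up; crude 5: Ac2O, pyridine, 4-(dimethylamino)pyridine (cat.), CH2Cl2, 0 °C
Reagents that add atoms: N,O-dimethylhydroxylamine hydrochloride (CNOC.Cl); acetic anhydride (CC(=O)OC(C)=O)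
Why: Weinreb aminolysis (acyl–oxygen cleavage of the strained lactone by the aluminium amide, C3–O bond untouched) followed at once by acetylation, which caps the cis γ-hydroxy amide before it can relactonise; C2 and C3 keep their configuration.

Step 4
Reactants: 6 (2S,3S)-5-acetyl-2-{2-[methoxy(methyl)amino]-2-oxoethyl}-2,3-dihydro-1-benzofuran-3-yl acetate
Product: 7 (2S,3S)-5-[(1R)-1-hydroxyethyl]-2-{2-[methoxy(methyl)amino]-2-oxoethyl}-2,3-dihydro-1-benzofuran-3-yl acetate
Conditions: RuCl[(R,R)-TsDPEN](p-cymene) (1 mol%), HCO2Na (5 equiv), H2O/DMF (1:1), 40 °C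
Reagents that add atoms: none
Why: Noyori asymmetric transfer hydrogenation of the aryl methyl ketone, in which the (R,R) catalyst gives the (R)-1-arylethanol as it does with acetophenone; the neutral aqueous formate leaves the benzylic acetate, the Weinreb amide and C2/C3 untouched.

Step 5
Reactants: 7 (2S,3S)-5-[(1R)-1-hydroxyethyl]-2-{2-[methoxy(methyl)amino]-2-oxoethyl}-2,3-dihydro-1-benzofuran-3-yl acetate
Product: 8 (1R)-1-[(2S,3S)-3-(acetyloxy)-2-{2-[methoxy(methyl)amino]-2-oxoethyl}-2,3-dihydro-1-benzofuran-5-yl]ethyl (2E)-2-methylbut-2-enoate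
Conditions: tiglic acid (1.5 equiv), N-(3-dimethylaminopropyl)-N′-ethylcarbodiimide hydrochloride (EDC·HCl), 4-(dimethylamino)pyridine, CH2Cl2, 0 → 25 °C
Reagents that add atoms: (2E)-2-methylbut-2-enoic acid, tiglic acid (OC(=O)/C(C)=C/C)
Why: Steglich esterification acylates the only free hydroxyl at oxygen, so the (R) centre is retained, and it avoids the HCl and the vinylketene (deconjugation) pathway of the acid chloride.

Step 6
Reactants: 8 (1R)-1-[(2S,3S)-3-(acetyloxy)-2-{2-[methoxy(methyl)amino]-2-oxoethyl}-2,3-dihydro-1-benzofuran-5-yl]ethyl (2E)-2-methylbut-2-enoate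
Product: 9 (1R)-1-[(2S,3S)-3-(acetyloxy)-2-(2-oxoethyl)-2,3-dihydro-1-benzofuran-5-yl]ethyl (2E)-2-methylbut-2-enoate
Conditions: Cp2Zr(H)Cl (1.5 equiv), THF, 25 °C, 20 min; H2O work-up; used crude
Reagents that add atoms: none
Why: Chemoselective amide-to-aldehyde reduction with the Schwartz reagent (hydrozirconation of the amide C=O), which is much faster on the Weinreb amide than on the acetate or the conjugated tiglate and uses no base, so C2 and C3 are not touched.

Step 7
Reactants: 9 (1R)-1-[(2S,3S)-3-(acetyloxy)-2-(2-oxoethyl)-2,3-dihydro-1-benzofuran-5-yl]ethyl (2E)-2-methylbut-2-enoate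
Product: 11 (1R)-1-[(2S,3S)-3-(acetyloxy)-2-(3-oxoprop-1-en-2-yl)-2,3-dihydro-1-benzofuran-5-yl]ethyl (2E)-2-methylbut-2-enoate, via Mannich base 10 (not isolated)
Conditions: [CH2=NMe2]I (2 equiv), Et3N (3 equiv), CH2Cl2, 25 °C
Reagents that add atoms: N,N-dimethylmethyleneiminium iodide, Eschenmoser's salt (C=[N+](C)C.[I-])
Why: Mannich reaction of the aldehyde enol with the iminium salt followed by loss of dimethylamine (α-methylenation with Eschenmoser's salt); the new carbon is sp2, C2 is not deprotonated, and fast Mannich capture is relied on to outrun β-elimination of the aryloxy group.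

**Compound list**
1 | 5-acetyl-2-hydroxybenzaldehyde | CC(=O)c1ccc(O)c(C=O)c1 | starting material
2 | propynal | C#CC=O | starting material
3 | (2E)-3-(4-acetyl-2-formylphenoxy)prop-2-enal | CC(=O)c1ccc(O/C=C/C=O)c(C=O)c1 | intermediate
4 | (3aS,8bS)-7-acetyl-3a,8b-dihydrofuro[3,2-b][1]benzofuran-2(3H)-one | O=C1C[C@@H]2Oc3ccc(C(C)=O)cc3[C@@H]2O1 | intermediate
5 | 2-[(2S,3S)-5-acetyl-3-hydroxy-2,3-dihydro-1-benzofuran-2-yl]-N-methoxy-N-methylacetamide | CON(C)C(=O)C[C@@H]1Oc2ccc(C(C)=O)cc2[C@@H]1O | intermediate (not isolated)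
6 | (2S,3S)-5-acetyl-2-{2-[methoxy(methyl)amino]-2-oxoethyl}-2,3-dihydro-1-benzofuran-3-yl acetate | CON(C)C(=O)C[C@@H]1Oc2ccc(C(C)=O)cc2[C@@H]1OC(C)=O | intermediate
7 | (2S,3S)-5-[(1R)-1-hydroxyethyl]-2-{2-[methoxy(methyl)amino]-2-oxoethyl}-2,3-dihydro-1-benzofuran-3-yl acetate | CON(C)C(=O)C[C@@H]1Oc2ccc([C@@H](C)O)cc2[C@@H]1OC(C)=O | intermediate
8 | (1R)-1-[(2S,3S)-3-(acetyloxy)-2-{2-[methoxy(methyl)amino]-2-oxoethyl}-2,3-dihydro-1-benzofuran-5-yl]ethyl (2E)-2-methylbut-2-enoate | CON(C)C(=O)C[C@@H]1Oc2ccc([C@@H](C)OC(=O)/C(C)=C/C)cc2[C@@H]1OC(C)=O | intermediate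
9 | (1R)-1-[(2S,3S)-3-(acetyloxy)-2-(2-oxoethyl)-2,3-dihydro-1-benzofuran-5-yl]ethyl (2E)-2-methylbut-2-enoate | O=CC[C@@H]1Oc2ccc([C@@H](C)OC(=O)/C(C)=C/C)cc2[C@@H]1OC(C)=O | intermediate
10 | (1R)-1-[(2S,3S)-3-(acetyloxy)-2-[3-(dimethylamino)-1-oxopropan-2-yl]-2,3-dihydro-1-benzofuran-5-yl]ethyl (2E)-2-methylbut-2-enoate (both epimers at the new α-carbon) | CN(C)CC(C=O)[C@@H]1Oc2ccc([C@@H](C)OC(=O)/C(C)=C/C)cc2[C@@H]1OC(C)=O | intermediate (not isolated)
11 | (1R)-1-[(2S,3S)-3-(acetyloxy)-2-(3-oxoprop-1-en-2-yl)-2,3-dihydro-1-benzofuran-5-yl]ethyl (2E)-2-methylbut-2-enoate | C=C(C=O)[C@@H]1Oc2ccc([C@@H](C)OC(=O)/C(C)=C/C)cc2[C@@H]1OC(C)=O | target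

**Step count and risks**
Total step count: 7. Longest linear sequence: 7 steps (1 → 11).

Most likely to fail, first: step 2. The carbene may instead add to the aryl aldehyde and close by a Stetter reaction, it may be consumed by addition–elimination at the aryloxy-enal, or the aryloxide may be expelled after β-protonation; the enantioselectivity is also untested. The fallback makes the same C2–C3 bond from the acyl anion of the aryl aldehyde and sets all three stereocentres by reduction. It sets out from 1, which adds to methyl propiolate (N-methylmorpholine cat., CH2Cl2) to give methyl (2E)-3-(4-acetyl-2-formylphenoxy)prop-2-enoate F1. An intramolecular Stetter reaction (2-(pentafluorophenyl)-6,7-dihydro-5H-pyrrolo[2,1-c][1,2,4]triazol-2-ium tetrafluoroborate, Et3N, toluene) gives racemic, configurationally labile methyl 2-(5-acetyl-3-oxo-2,3-dihydro-1-benzofuran-2-yl)acetate F2. RuCl[(R,R)-TsDPEN](p-cymene) with HCO2H/Et3N then reduces both ketones, the ring ketone under dynamic kinetic resolution to the cis alcohol, giving methyl 2-{(2S,3S)-3-hydroxy-5-[(1R)-1-hydroxyethyl]-2,3-dihydro-1-benzofuran-2-yl}acetate F3. This lactonises to (3aS,8bS)-7-[(1R)-1-hydroxyethyl]-3a,8b-dihydrofuro[3,2-b][1]benzofuran-2(3H)-one F4. Esterification as in step 5 gives (1R)-1-[(3aS,8bS)-2-oxo-2,3,3a,8b-tetrahydrofuro[3,2-b][1]benzofuran-7-yl]ethyl (2E)-2-methylbut-2-enoate F5. Aminolysis as in step 3 gives (1R)-1-[(2S,3S)-3-hydroxy-2-{2-[methoxy(methyl)amino]-2-oxoethyl}-2,3-dihydro-1-benzofuran-5-yl]ethyl (2E)-2-methylbut-2-enoate F6, and its acetylation comes back to the route at 8.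

Second: step 7. The enol(ate) of 9 carries the ring aryloxy group in the β-position, so retro-oxa-Michael opening of the dihydrofuran ring (with C2 epimerisation or decomposition) can compete with the Mannich/elimination sequence. The fallback puts the methylene on without a free enolate and without base in the elimination. It sets out from 9, which is silylated (Me3SiOTf, Et3N, CH2Cl2, −78 °C) to (1R)-1-[(2S,3S)-3-(acetyloxy)-2-{2-[(trimethylsilyl)oxy]ethenyl}-2,3-dihydro-1-benzofuran-5-yl]ethyl (2E)-2-methylbut-2-enoate F7. A Mukaiyama–Mannich reaction with [CH2=NMe2]I gives the Mannich base 10, now isolated as the free amine. 3-Chloroperbenzoic acid at 0 °C gives (1R)-1-[(2S,3S)-3-(acetyloxy)-2-[3-(dimethyloxidoamino)-1-oxopropan-2-yl]-2,3-dihydro-1-benzofuran-5-yl]ethyl (2E)-2-methylbut-2-enoate F8 (the N-oxide of 10), whose thermal Cope elimination comes back to the route at 11.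

Third: step 1. Propynal polymerises readily under amine bases, and 3 is a vinylogous aryl ester that the amine catalyst can cleave. The fallback builds the aryloxy-enal by vinylogous Vilsmeier addition–elimination instead of alkyne hydro-aryloxylation. It sets out from 1: 3-(dimethylamino)acrolein and oxalyl chloride (CH2Cl2, 0 °C) give (E)-3-chloro-N,N-dimethylprop-2-en-1-iminium chloride F9. The phenoxide of 1 (Et3N) displaces the vinylic chloride to give (E)-3-(4-acetyl-2-formylphenoxy)-N,N-dimethylprop-2-en-1-iminium chloride F10, and aqueous NaHCO3 hydrolysis comes back to the route at 3.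

**Further compounds**
F1 | step 2 | methyl (2E)-3-(4-acetyl-2-formylphenoxy)prop-2-enoate | COC(=O)/C=C/Oc1ccc(C(C)=O)cc1C=O
F2 | step 2 | methyl 2-(5-acetyl-3-oxo-2,3-dihydro-1-benzofuran-2-yl)acetate (racemic) | COC(=O)CC1Oc2ccc(C(C)=O)cc2C1=O
F3 | step 2 | methyl 2-{(2S,3S)-3-hydroxy-5-[(1R)-1-hydroxyethyl]-2,3-dihydro-1-benzofuran-2-yl}acetate | COC(=O)C[C@@H]1Oc2ccc([C@@H](C)O)cc2[C@@H]1O
F4 | step 2 | (3aS,8bS)-7-[(1R)-1-hydroxyethyl]-3a,8b-dihydrofuro[3,2-b][1]benzofuran-2(3H)-one | O=C1C[C@@H]2Oc3ccc([C@@H](C)O)cc3[C@@H]2O1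
F5 | step 2 | (1R)-1-[(3aS,8bS)-2-oxo-2,3,3a,8b-tetrahydrofuro[3,2-b][1]benzofuran-7-yl]ethyl (2E)-2-methylbut-2-enoate | O=C1C[C@@H]2Oc3ccc([C@@H](C)OC(=O)/C(C)=C/C)cc3[C@@H]2O1
F6 | step 2 | (1R)-1-[(2S,3S)-3-hydroxy-2-{2-[methoxy(methyl)amino]-2-oxoethyl}-2,3-dihydro-1-benzofuran-5-yl]ethyl (2E)-2-methylbut-2-enoate | CON(C)C(=O)C[C@@H]1Oc2ccc([C@@H](C)OC(=O)/C(C)=C/C)cc2[C@@H]1O
F7 | step 7 | (1R)-1-[(2S,3S)-3-(acetyloxy)-2-{2-[(trimethylsilyl)oxy]ethenyl}-2,3-dihydro-1-benzofuran-5-yl]ethyl (2E)-2-methylbut-2-enoate (enol ether E/Z mixture) | C[Si](C)(C)OC=C[C@@H]1Oc2ccc([C@@H](C)OC(=O)/C(C)=C/C)cc2[C@@H]1OC(C)=O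
F8 | step 7 | (1R)-1-[(2S,3S)-3-(acetyloxy)-2-[3-(dimethyloxidoamino)-1-oxopropan-2-yl]-2,3-dihydro-1-benzofuran-5-yl]ethyl (2E)-2-methylbut-2-enoate (N-oxide of 10) | C[N+](C)([O-])CC(C=O)[C@@H]1Oc2ccc([C@@H](C)OC(=O)/C(C)=C/C)cc2[C@@H]1OC(C)=O
F9 | step 1 | (E)-3-chloro-N,N-dimethylprop-2-en-1-iminium chloride | C[N+](C)=C/C=C/Cl.[Cl-]
F10 | step 1 | (E)-3-(4-acetyl-2-formylphenoxy)-N,N-dimethylprop-2-en-1-iminium chloride | C[N+](C)=C/C=C/Oc1ccc(C(C)=O)cc1C=O.[Cl-]
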